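**Retrosynthetic overview**

1. Numbering (ent-kaurane): ring A = C1–C5 and C10 (C18, C20 = CH3; C19, C6 = CO2H); the bicyclo[3.2.1]octane = C8, C9, C11–C16 (C7 = CHO, C17 = CH2).
2. Late disconnections: the diacid comes from its C19/C6 cyclic anhydride; the C9–C10 bond comes from a decarboxylative Giese addition of a ring-A tertiary radical (a temporary carboxyl on C10) to a bicyclic enone.
3. Key disconnection: ring A by a one-flask [3+3] bis-alkylation (C1–C10 and C3–C4) of a lactone/ester dianion with 1,3-dibromopropane, followed in the same flask by angular methylation. Enabling feature: C4 and C10 flank C5 and are both α to a carbonyl (C19 lactone; sacrificial ester on C10), C6 is held at the acetal level so C5–H is not acidic, and C1–C3 are three plain methylenes.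
4. The lactone arises from a menthyloxy butenolide by Michael addition (sets C5); the enone from a catalytic asymmetric Diels–Alder reaction (ring C, C8), a gold Conia-ene closure (ring D, C13) and dehydrogenation.
5. Ring order: γ-lactone (purchased) → ring A (key step); separately ring C → ring D; then union at C9–C10 and hydrolysis.

Key step: step 2

Remark: d-menthyl = (1S,2R,5S)-5-methyl-2-(propan-2-yl)cyclohexyl; both antipodes of the menthyloxy butenolide and of the oxazaborolidine are assumed purchasable, and the sense of induction in step 10 is assigned from the accepted formyl C–H···O pre-transition-state model, so the antipodal catalyst is used if the first adduct proves to be the mirror image.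

**Route**

Step 1
Reactants: 1 (5S)-5-(d-menthyloxy)furan-2(5H)-one; 2 benzyl propanoate
Product: 3 benzyl 2-[(2S,3R)-2-(d-menthyloxy)-5-oxooxolan-3-yl]propanoate (2,3-trans; epimers at the propanoate α-carbon)
Conditions: LDA, THF, −78 °C; then 1, −78 °C; AcOH quench
Reagents that add atoms: none
Why: Michael addition of the lithium ester enolate to the butenolide should occur on the face anti to the γ-menthyloxy group, which sets C5 under control of the acetal carbon; the side-chain α-carbon (future C10) needs no control because it is enolised in step 2.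

Step 2
Reactants: 3 benzyl 2-[(2S,3R)-2-(d-menthyloxy)-5-oxooxolan-3-yl]propanoate; 4 1,3-dibromopropane
Product: 6 benzyl (3S,3aS,7aR)-3-(d-menthyloxy)-4,7a-dimethyl-1-oxooctahydro-2-benzofuran-4-carboxylate (epimers at the ester-bearing carbon), via ring-fusion C–H lactone 5 (not isolated)
Conditions: LDA (2.2 equiv), THF, −78 to −40 °C; DMPU, 4 (1.0 equiv), −78 to 0 °C; then LDA (1.1 equiv), −78 °C; MeI, −78 to −20 °C
Reagents that add atoms: iodomethane, CI
Why: Two deprotonations give the lactone enolate (C4) and the benzyl ester enolate (C10), the only acidic C–H bonds because C6 is kept at the acetal level, and this dianion is alkylated twice by 1,3-dibromopropane, first intermolecularly and then by 6-exo-tet closure, so that C1–C10 and C3–C4 form in one flask and ring A appears; the closest known reaction type is the annulation of diester and lactone dianions with α,ω-dihalides. The third equivalent of base drives any material first alkylated at C4 to close through its C10 enolate and converts all of 5 into the ring-fusion enolate. Iodomethane should then attack the face anti to the C5–C10 bond (angular alkylation of a fused γ-lactone enolate), which fixes quaternary C4 with the cis ring fusion that puts C19 and C6 on one face, under control of the C5 centre from step 1. C10 also becomes quaternary, as an epimer mixture that is of no consequence because this centre is flattened to a radical in step 13. The selectivities needed are C- over O-alkylation, secured because C-closure gives a six-membered ring whereas O-closure would need an eight-membered one, and cyclisation over oligomerisation, secured by one equivalent of dihalide at moderate dilution.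

Step 3
Reactants: 6 benzyl (3S,3aS,7aR)-3-(d-menthyloxy)-4,7a-dimethyl-1-oxooctahydro-2-benzofuran-4-carboxylate
Product: 7 benzyl (3aS,7aR)-3-hydroxy-4,7a-dimethyl-1-oxooctahydro-2-benzofuran-4-carboxylate (lactol; epimers at the lactol and ester-bearing carbons)
Conditions: 2 M HCl, 1,4-dioxane, 60 °C
Reagents that add atoms: water, O
Why: Acid hydrolysis of the pseudo-ester (mixed acylal) should release the menthol auxiliary and leave the γ-hydroxy lactone, with the hindered benzyl ester and all carbon stereocentres untouched.

Step 4
Reactants: 7 benzyl (3aS,7aR)-3-hydroxy-4,7a-dimethyl-1-oxooctahydro-2-benzofuran-4-carboxylate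
Product: 8 benzyl (3aS,7aR)-4,7a-dimethyl-1,3-dioxooctahydro-2-benzofuran-4-carboxylate (cis-fused anhydride)
Conditions: CrO3, H2SO4, acetone, 0 °C
Reagents that add atoms: none
Why: Jones oxidation of the hemiacylal should give the cyclic anhydride, so C6 reaches the acid level while still tied to C19 and the cis-diacid stays masked and regiodefined.

Step 5
Reactants: 8 benzyl (3aS,7aR)-4,7a-dimethyl-1,3-dioxooctahydro-2-benzofuran-4-carboxylate
Product: 9 (3aS,7aR)-4,7a-dimethyl-1,3-dioxooctahydro-2-benzofuran-4-carboxylic acid
Conditions: H2 (1 atm), 10% Pd/C, EtOAc, rt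
Reagents that add atoms: none
Why: Hydrogenolysis of the benzyl ester in an aprotic solvent should free the sacrificial C10 carboxylic acid without opening the anhydride.

Step 6
Reactants: 9 (3aS,7aR)-4,7a-dimethyl-1,3-dioxooctahydro-2-benzofuran-4-carboxylic acid
Product: 10 1,3-dioxoisoindolin-2-yl ester of acid 9 (N-acyloxyphthalimide)
Conditions: N-hydroxyphthalimide, DIC, CH2Cl2, 0 °C to rt
Reagents that add atoms: N-hydroxyphthalimide, O=C1c2ccccc2C(=O)N1O
Why: Carbodiimide esterification without a nucleophilic catalyst should convert the tertiary acid into the redox-active ester while leaving the hindered anhydride closed.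

Step 7
Reactants: 11 pent-4-yn-1-ol
Product: 12 pent-4-ynal
Conditions: PhI(OAc)2, TEMPO (10 mol %), CH2Cl2, rt
Reagents that add atoms: none
Why: Oxoammonium-mediated oxidation of a primary alcohol should stop at the aldehyde and tolerate the terminal alkyne.

Step 8
Reactants: 12 pent-4-ynal
Product: 13 2-methylidenepent-4-ynal
Conditions: 37% aq. CH2O, pyrrolidine (10 mol %), EtCO2H (10 mol %), i-PrOH, 45 °C; used freshly
Reagents that add atoms: formaldehyde, C=O
Why: Amine-catalysed α-methylenation (Mannich condensation then elimination) should give the α-substituted acrolein that carries C7, C8, C14 and the propargyl arm C15–C17.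

Step 9
Reactants: 14 but-3-en-2-one
Product: 15 (buta-1,3-dien-2-yloxy)tri(propan-2-yl)silane
Conditions: TIPSOTf, Et3N, CH2Cl2, 0 °C
Reagents that add atoms: triisopropylsilyl trifluoromethanesulfonate, CC(C)[Si](OS(=O)(=O)C(F)(F)F)(C(C)C)C(C)C
Why: Soft enolisation and O-silylation of the enone should give the robust 2-silyloxydiene.

Step 10
Reactants: 13 2-methylidenepent-4-ynal; 15 (buta-1,3-dien-2-yloxy)tri(propan-2-yl)silane
Product: 16 (1R)-1-(prop-2-yn-1-yl)-4-{[tri(propan-2-yl)silyl]oxy}cyclohex-3-ene-1-carbaldehyde
Conditions: (R)-3,3-diphenyl-1-(o-tolyl)tetrahydropyrrolo[1,2-c][1,3,2]oxazaborole (20 mol %), HNTf2 (17 mol %), CH2Cl2, −78 °C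
Reagents that add atoms: none
Why: Oxazaborolidinium-catalysed Diels–Alder reaction with the 2-silyloxy group directing "para" regiochemistry should build ring C, and the catalyst-controlled face of the dienophile sets quaternary C8, whose chirality is encoded in the position of the enol ether.

Step 11
Reactants: 16 (1R)-1-(prop-2-yn-1-yl)-4-{[tri(propan-2-yl)silyl]oxy}cyclohex-3-ene-1-carbaldehyde
Product: 17 (1R,5R)-6-methylidene-4-oxobicyclo[3.2.1]octane-1-carbaldehyde
Conditions: [(t-Bu)2(2-biphenylyl)PAu(NCMe)]SbF6 (5 mol %), CH2Cl2/MeOH 10:1, rt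
Reagents that add atoms: none
Why: Gold-catalysed Conia-ene cyclisation (5-exo-dig attack of the silyl enol ether carbon C13 on the activated alkyne) should close ring D with the exocyclic methylene, and because only the enol-ether carbon can attack, the regiochemistry from step 10 becomes the configuration of both bridgeheads.

Step 12
Reactants: 17 (1R,5R)-6-methylidene-4-oxobicyclo[3.2.1]octane-1-carbaldehyde
Product: 18 (1R,5R)-6-methylidene-4-oxobicyclo[3.2.1]oct-2-ene-1-carbaldehyde
Conditions: 2-iodoxybenzoic acid, DMSO/toluene, 70 °C
Reagents that add atoms: none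
Why: Iodoxybenzoic acid dehydrogenation of the ketone should give the C9=C11 enone regiospecifically, since the other α-carbon (C13) is a bridgehead that cannot enolise and the aldehyde has no α-hydrogen.

Step 13
Reactants: 10 1,3-dioxoisoindolin-2-yl ester of acid 9; 18 (1R,5R)-6-methylidene-4-oxobicyclo[3.2.1]oct-2-ene-1-carbaldehyde
Product: 19 C19/C6 cyclic anhydride of the target
Conditions: 10 (1.5 equiv), Ru(bpy)3(PF6)2 (2 mol %), diethyl 1,4-dihydro-2,6-dimethylpyridine-3,5-dicarboxylate (1.5 equiv), i-Pr2NEt·HBF4, CH2Cl2, blue LEDs, rt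
Reagents that add atoms: none
Why: Decarboxylative Giese reaction: reductive fragmentation of the N-acyloxyphthalimide gives the planar tertiary C10 radical, which should add to the enone β-carbon C9 on the exo face anti to the two-carbon bridge (sets C9) and through its own face anti to the vicinal anhydride ring (sets C10, methyl cis to C6), after which the dihydropyridine supplies the hydrogen atom at C11.

Step 14
Reactants: 19 C19/C6 cyclic anhydride of the target
Product: 20 7,12-dioxo-6,7-seco-ent-kaur-16-ene-6,19-dioic acid (target)
Conditions: LiOH, THF/H2O, 0 °C; then 1 M HCl to pH 2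
Reagents that add atoms: water, O
Why: Hydroxide should open the anhydride at the less hindered C6 carbonyl to give the cis-diacid, while the non-enolisable aldehyde, the ketone and the exocyclic alkene are inert at 0 °C.

**Compound list**

1 | (5S)-5-(d-menthyloxy)furan-2(5H)-one | O=C1C=C[C@@H](O[C@H]2C[C@@H](C)CC[C@@H]2C(C)C)O1 | starting material
2 | benzyl propanoate | CCC(=O)OCc1ccccc1 | starting material
3 | benzyl 2-[(2S,3R)-2-(d-menthyloxy)-5-oxooxolan-3-yl]propanoate (side-chain epimers) | O=C1C[C@H](C(C)C(=O)OCc2ccccc2)[C@@H](O[C@H]3C[C@@H](C)CC[C@@H]3C(C)C)O1 | intermediate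
4 | 1,3-dibromopropane | BrCCCBr | starting material
5 | benzyl (3S)-3-(d-menthyloxy)-4-methyl-1-oxooctahydro-2-benzofuran-4-carboxylate (ring-fusion C–H lactone; ring-fusion CH next to the acetal configured as in 6; epimers at the other ring-fusion carbon and at the ester-bearing carbon) | O=C1O[C@H](O[C@H]3C[C@@H](C)CC[C@@H]3C(C)C)[C@@H]2C1CCCC2(C)C(=O)OCc4ccccc4 | intermediate (not isolated)
6 | benzyl (3S,3aS,7aR)-3-(d-menthyloxy)-4,7a-dimethyl-1-oxooctahydro-2-benzofuran-4-carboxylate (epimers at the ester-bearing carbon) | O=C1O[C@H](O[C@H]3C[C@@H](C)CC[C@@H]3C(C)C)[C@@H]2[C@@]1(C)CCCC2(C)C(=O)OCc4ccccc4 | intermediate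
7 | benzyl (3aS,7aR)-3-hydroxy-4,7a-dimethyl-1-oxooctahydro-2-benzofuran-4-carboxylate (lactol) | O=C1OC(O)[C@@H]2[C@@]1(C)CCCC2(C)C(=O)OCc3ccccc3 | intermediate
8 | benzyl (3aS,7aR)-4,7a-dimethyl-1,3-dioxooctahydro-2-benzofuran-4-carboxylate | O=C1OC(=O)[C@@H]2[C@@]1(C)CCCC2(C)C(=O)OCc3ccccc3 | intermediate
9 | (3aS,7aR)-4,7a-dimethyl-1,3-dioxooctahydro-2-benzofuran-4-carboxylic acid | O=C1OC(=O)[C@@H]2[C@@]1(C)CCCC2(C)C(=O)O | intermediate
10 | 1,3-dioxoisoindolin-2-yl ester of acid 9 | O=C1OC(=O)[C@@H]2[C@@]1(C)CCCC2(C)C(=O)ON3C(=O)c4ccccc4C3=O | intermediate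
11 | pent-4-yn-1-ol | OCCCC#C | starting material
12 | pent-4-ynal | O=CCCC#C | intermediate
13 | 2-methylidenepent-4-ynal | C=C(CC#C)C=O | intermediate
14 | but-3-en-2-one | CC(=O)C=C | starting material
15 | (buta-1,3-dien-2-yloxy)tri(propan-2-yl)silane | C=CC(=C)O[Si](C(C)C)(C(C)C)C(C)C | intermediate
16 | (1R)-1-(prop-2-yn-1-yl)-4-{[tri(propan-2-yl)silyl]oxy}cyclohex-3-ene-1-carbaldehyde | O=C[C@@]1(CC#C)CC=C(O[Si](C(C)C)(C(C)C)C(C)C)CC1 | intermediate
17 | (1R,5R)-6-methylidene-4-oxobicyclo[3.2.1]octane-1-carbaldehyde | C=C1C[C@]2(C=O)C[C@H]1C(=O)CC2 | intermediate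
18 | (1R,5R)-6-methylidene-4-oxobicyclo[3.2.1]oct-2-ene-1-carbaldehyde | C=C1C[C@]2(C=O)C[C@H]1C(=O)C=C2 | intermediate
19 | C19/C6 cyclic anhydride of the target | C=C1C[C@]2(C=O)C[C@H]1C(=O)C[C@H]2[C@]1(C)CCC[C@@]3(C)C(=O)OC(=O)[C@@H]13 | intermediate
20 | 7,12-dioxo-6,7-seco-ent-kaur-16-ene-6,19-dioic acid (CNP0320711.1) | C=C1C[C@]2(C=O)C[C@H]1C(=O)C[C@H]2[C@]1(C)CCC[C@@](C)(C(=O)O)[C@H]1C(=O)O | target

**Step count**

Total: 14 steps. Longest linear sequence: 8 steps (1, 2, 3, 4, 5, 6, 13, 14).

**Steps most likely to fail**

Step 13. The tertiary radical may be reduced before it adds, because the enone β-carbon is flanked by a quaternary bridgehead, or it may add with poor facial selectivity at C10. The fallback builds ring C onto ring A instead of joining two finished halves. It sets out from 10: the same photoredox conditions with unhindered but-3-yn-2-one, followed by iodine-catalysed equilibration, give the (E)-enone F1 (C10 is set here with a small acceptor). TIPSOTf/Et3N converts it into the 2-silyloxydiene F2. The (S)-oxazaborolidinium-catalysed Diels–Alder reaction with 13 (endo, catalyst-controlled) gives the ring-C silyl enol ether F3. HF·pyridine gives the ketone F4, and TBSOTf/Et3N enolises away from the substituted C9 side to the enol ether F5. The gold catalyst of step 11 then closes ring D, and the route is rejoined at 19.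

Step 2. Intermolecular second alkylation (oligomers), elimination of the dihalide or stalled mono-alkylation may outrun ring closure. The fallback makes the two ring bonds in separate events. It sets out from 2: the lithium enolate is alkylated with 1-bromo-3-chloropropane to give benzyl 5-chloro-2-methylpentanoate F6. Its lithium enolate adds to 1, and the resulting lactone enolate closes ring A by intramolecular alkylation (Michael-initiated ring closure, NaI/DMPU on warming) to give 5. This is methylated with LDA/MeI as in the second half of step 2, and the route is rejoined at 6.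

Step 11. Protodesilylation of the enol ether before cyclisation would erase the only element of chirality, and the free aldehyde may compete for the activated alkyne. The fallback locks the stereocentre in an enone before ring D is closed. It sets out from 13 and 15: the antipodal (S)-oxazaborolidinium catalyst gives the enantiomeric adduct F7. Pd(OAc)2 (cat.)/O2 in DMSO (Saegusa–Ito oxidation) converts it into the enone F8, whose configuration no longer depends on a silyl group. TBSOTf/Et3N gives the cross-conjugated dienol ether F9, since only C13 carries α-hydrogens. The gold-catalysed Conia-ene closure then gives the enone directly; the route is rejoined at 18 and step 12 is no longer needed.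

Further compounds
F1 | step 13 | (3aS,7aR)-4,7a-dimethyl-4-[(1E)-3-oxobut-1-en-1-yl]hexahydro-2-benzofuran-1,3-dione (quaternary carbon as in 19) | CC(=O)/C=C/[C@]1(C)CCC[C@@]2(C)C(=O)OC(=O)[C@@H]12
F2 | step 13 | 2-(triisopropylsilyloxy)diene from F1 | C=C(O[Si](C(C)C)(C(C)C)C(C)C)/C=C/[C@]1(C)CCC[C@@]2(C)C(=O)OC(=O)[C@@H]12
F3 | step 13 | Diels–Alder adduct of F2 and 13 (ring-C silyl enol ether; formyl cis to ring A) | O=C[C@@]1(CC#C)CCC(O[Si](C(C)C)(C(C)C)C(C)C)=C[C@H]1[C@]2(C)CCC[C@@]3(C)C(=O)OC(=O)[C@@H]23
F4 | step 13 | ring-C ketone from F3 | O=C[C@@]1(CC#C)CCC(=O)C[C@H]1[C@]2(C)CCC[C@@]3(C)C(=O)OC(=O)[C@@H]23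
F5 | step 13 | tert-butyldimethylsilyl enol ether of F4 toward C13 | O=C[C@@]1(CC#C)CC=C(O[Si](C)(C)C(C)(C)C)C[C@H]1[C@]2(C)CCC[C@@]3(C)C(=O)OC(=O)[C@@H]23
F6 | step 2 | benzyl 5-chloro-2-methylpentanoate (racemic) | CC(CCCCl)C(=O)OCc1ccccc1
F7 | step 11 | (1S)-1-(prop-2-yn-1-yl)-4-{[tri(propan-2-yl)silyl]oxy}cyclohex-3-ene-1-carbaldehyde | O=C[C@]1(CC#C)CC=C(O[Si](C(C)C)(C(C)C)C(C)C)CC1
F8 | step 11 | (1R)-4-oxo-1-(prop-2-yn-1-yl)cyclohex-2-ene-1-carbaldehyde | O=C[C@@]1(CC#C)CCC(=O)C=C1
F9 | step 11 | (1R)-4-[(tert-butyldimethylsilyl)oxy]-1-(prop-2-yn-1-yl)cyclohexa-2,4-diene-1-carbaldehyde | O=C[C@@]1(CC#C)CC=C(O[Si](C)(C)C(C)(C)C)C=C1
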